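Both furans are fragile towards acid and oxidants, so they are built in the final flask. Each 3-alkylfuran (ring A on chain carbon C1, ring B on C11) is disconnected at the bond between ring carbons 3 and 4. Ring carbon 3, which carries the chain, becomes a chain-end 1,1-disubstituted alkene, and ring carbons 4 and 5 come from acrolein. The precursor is therefore an acyclic bis(mixed acrolein acetal) of two 2-alkylallyl alcohols that already holds the C6 acetate, the E-C3=C4 alkene and both stereocentres. One twofold ring-closing metathesis forms both dihydrofuran rings and both ring C3=C4 bonds; loss of ethanol then aromatises them.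

Key step: step 15

Remarks: chain atoms are numbered C1 (CH2 on furan ring A) to C11 (CH2 on furan ring B), as in the target. Assumption: the B-allenyl borane made from (+)-α-pinene is taken to attack the si face of (S)-citronellal, as the analogous B-allyl borane does with unbranched aldehydes; should the sense prove opposite, the reagent from (−)-α-pinene is to be used.

Step 1
Reactants: 1 2-bromoprop-2-en-1-ol
Product: 2 [(2-bromoprop-2-en-1-yl)oxy](tert-butyl)dimethylsilane
Conditions: TBSCl, imidazole, CH2Cl2, 0 °C → rt
Reagents that add atoms: tert-butyl(chloro)dimethylsilane, CC(C)(C)[Si](C)(C)Cl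
Why: Silylation of a primary allylic alcohol with a silyl chloride and imidazole is general, and the alkenyl bromide is inert to it.

Step 2
Reactants: 2 [(2-bromoprop-2-en-1-yl)oxy](tert-butyl)dimethylsilane; 3 (2-tert-butoxy-2-oxoethyl)zinc bromide (commercial solution, or from tert-butyl bromoacetate and Zn dust)
Product: 4 tert-butyl 3-({[tert-butyl(dimethyl)silyl]oxy}methyl)but-3-enoate
Conditions: Pd(dba)2 (2 mol%), P(t-Bu)3 (2 mol%), THF, rt
Reagents that add atoms: none
Why: Palladium-catalysed cross-coupling of a Reformatsky reagent with an alkenyl bromide (Negishi-type α-vinylation of a zinc ester enolate) should proceed by oxidative addition of zerovalent palladium into the carbon–bromine bond, transmetalation and reductive elimination, under neutral conditions that do not move the alkene into conjugation with the ester.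

Step 3
Reactants: 4 tert-butyl 3-({[tert-butyl(dimethyl)silyl]oxy}methyl)but-3-enoate
Product: 5 3-({[tert-butyl(dimethyl)silyl]oxy}methyl)but-3-en-1-ol
Conditions: LiAlH4, Et2O, 0 °C
Reagents that add atoms: none
Why: Hydride reduction of the ester with LiAlH4 should give the primary alcohol and leave the silyl ether and the isolated 1,1-disubstituted alkene untouched at 0 °C.

Step 4
Reactants: 5 3-({[tert-butyl(dimethyl)silyl]oxy}methyl)but-3-en-1-ol
Product: 6 tert-butyl[(4-iodo-2-methylidenebutyl)oxy]dimethylsilane
Conditions: I2, PPh3, imidazole, CH2Cl2, 0 °C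
Reagents that add atoms: iodine, II
Why: In this Garegg–Samuelsson (Appel-type) iodination the alkoxyphosphonium ion of the primary alcohol is displaced by iodide in an SN2 step, while imidazole buffers the silyl ether against acid.

Step 5
Reactants: 7 (S)-citronellol
Product: 8 (S)-citronellal
Conditions: TEMPO (10 mol%), PhI(OAc)2, CH2Cl2, rt
Reagents that add atoms: none
Why: TEMPO-catalysed oxidation (oxoammonium mechanism, PhI(OAc)2 as terminal oxidant) stops at the aldehyde, spares the trisubstituted alkene and cannot epimerise the methyl-bearing carbon, which is β to the carbonyl group.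

Step 6
Reactants: 8 (S)-citronellal
Product: 10 (4R,6S)-6,10-dimethylundec-9-en-1-yn-4-ol, via diisopinocampheylborinate ester 9 (not isolated)
Conditions: (−)-Ipc2BOMe [from (+)-α-pinene], allenylmagnesium bromide, Et2O, −78 °C → rt; then 8, −100 → −78 °C; NaOH, H2O2, 0 °C → rt
Reagents that add atoms: allenylmagnesium bromide, C=C=C[Mg]Br
Why: In this reagent-controlled asymmetric allenylboration the aldehyde binds to boron and the allenyl γ-carbon is delivered through a closed six-membered chair transition state (SE2'), which gives the homopropargylic and not the allenic alcohol, while the isopinocampheyl groups direct attack to the si face and so set the new carbinol centre (future C6) as R, largely independent of the remote methyl stereocentre.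

Step 7
Reactants: 10 (4R,6S)-6,10-dimethylundec-9-en-1-yn-4-ol
Product: 12 (4S,6R)-4-methylnon-8-yne-1,6-diol, via hydroxy aldehyde 11 (not isolated)
Conditions: O3 (1 equiv, Sudan Red 7B end point), CH2Cl2/MeOH, −78 °C; then NaBH4, −78 → 0 °C
Reagents that add atoms: ozone, [O-][O+]=O
Why: In this ozonolysis with reductive work-up the electron-rich trisubstituted alkene reacts with ozone far faster than the terminal alkyne, so one equivalent should cleave only the isopropylidene group, and NaBH4 then reduces the aldehyde to the primary alcohol at C11.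

Step 8
Reactants: 12 (4S,6R)-4-methylnon-8-yne-1,6-diol
Product: 14 (4S,6R,8E)-9-iodo-4,8-dimethylnon-8-ene-1,6-diol, via alkenylalane 13 (not isolated)
Conditions: Me3Al (5 equiv), Cp2ZrCl2 (0.25 equiv), CH2Cl2, 0 °C → rt; then I2, THF, −30 → 0 °C; aqueous Rochelle salt
Reagents that add atoms: trimethylaluminium, C[Al](C)C; iodine, II
Why: In the Negishi zirconium-catalysed carboalumination methyl and aluminium add syn across the terminal alkyne with methyl on the internal carbon (both hydroxyls being masked in the flask as aluminium alkoxides), and iodinolysis replaces aluminium with retention, which fixes the E geometry of the future C3=C4 alkene.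

Step 9
Reactants: 14 (4S,6R,8E)-9-iodo-4,8-dimethylnon-8-ene-1,6-diol
Product: 15 (1E,4R,6S)-1,9-diiodo-2,6-dimethylnon-1-en-4-ol
Conditions: I2 (1.1 equiv), PPh3, imidazole, CH2Cl2, 0 °C
Reagents that add atoms: iodine, II
Why: Garegg–Samuelsson iodination is strongly selective for primary over secondary alcohols because the SN2 displacement at the alkoxyphosphonium carbon is sterically controlled, so with a slight excess of reagent only the C11 hydroxyl should be replaced.

Step 10
Reactants: 15 (1E,4R,6S)-1,9-diiodo-2,6-dimethylnon-1-en-4-ol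
Product: 16 (1E,4R,6S)-1,9-diiodo-2,6-dimethylnon-1-en-4-yl acetate
Conditions: Ac2O, Et3N, DMAP (cat.), CH2Cl2, 0 °C → rt
Reagents that add atoms: acetic anhydride, CC(=O)OC(C)=O
Why: DMAP-catalysed acylation of the secondary alcohol installs the acetate of the target with retention at C6 and removes the only acidic proton before the organozinc steps.

Step 11
Reactants: 16 (1E,4R,6S)-1,9-diiodo-2,6-dimethylnon-1-en-4-yl acetate; 6 tert-butyl[(4-iodo-2-methylidenebutyl)oxy]dimethylsilane
Product: 18 (5E,8R,10S)-1-{[tert-butyl(dimethyl)silyl]oxy}-13-iodo-6,10-dimethyl-2-methylidenetridec-5-en-8-yl acetate, via homoallylzinc iodide 17 (not isolated)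
Conditions: 6, Zn dust (activated with BrCH2CH2Br and Me3SiCl), LiCl, THF, 30 °C; solution decanted from excess Zn, then 16, Pd(PPh3)4 (5 mol%), THF, rt
Reagents that add atoms: none
Why: In this Negishi cross-coupling of an alkenyl iodide with a homoallylic zinc reagent, zerovalent palladium inserts into the sp2 carbon–iodine bond much faster than into the unactivated primary alkyl iodide, the coupling retains the E geometry, and the acetate, silyl ether and alkyl iodide are tolerated by the organozinc.

Step 12
Reactants: 18 (5E,8R,10S)-1-{[tert-butyl(dimethyl)silyl]oxy}-13-iodo-6,10-dimethyl-2-methylidenetridec-5-en-8-yl acetate; 2 [(2-bromoprop-2-en-1-yl)oxy](tert-butyl)dimethylsilane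
Product: 20 (5E,8R,10S)-1,15-bis{[tert-butyl(dimethyl)silyl]oxy}-6,10-dimethyl-2,14-dimethylidenepentadec-5-en-8-yl acetate, via alkylzinc iodide 19 (not isolated)
Conditions: Zn dust (activated), LiCl, THF, 35 °C; then 2, Pd(OAc)2 (3 mol%), SPhos (6 mol%), THF, rt
Reagents that add atoms: none
Why: LiCl-promoted insertion of zinc into the primary alkyl iodide tolerates the acetate and the silyl ether, and the resulting alkylzinc iodide should undergo sp3–sp2 Negishi coupling with the 2-bromoallyl ether under palladium catalysis.

Step 13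
Reactants: 20 (5E,8R,10S)-1,15-bis{[tert-butyl(dimethyl)silyl]oxy}-6,10-dimethyl-2,14-dimethylidenepentadec-5-en-8-yl acetate
Product: 21 (5E,8R,10S)-1,15-dihydroxy-6,10-dimethyl-2,14-dimethylidenepentadec-5-en-8-yl acetate
Conditions: HF·pyridine, pyridine, THF, 0 °C → rt
Reagents that add atoms: none
Why: Fluoride-mediated desilylation of the two primary allylic silyl ethers is driven by Si–F bond formation and is mild enough to leave the secondary acetate in place, which cannot migrate to the distant hydroxyls.

Step 14
Reactants: 21 (5E,8R,10S)-1,15-dihydroxy-6,10-dimethyl-2,14-dimethylidenepentadec-5-en-8-yl acetate; 22 acrolein diethyl acetal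
Product: 23 (5E,8R,10S)-1,15-bis[(1-ethoxyprop-2-en-1-yl)oxy]-6,10-dimethyl-2,14-dimethylidenepentadec-5-en-8-yl acetate (mixture of acetal epimers)
Conditions: 22 (10 equiv), PPTS (10 mol%), toluene, 40 °C, reduced pressure (removal of EtOH); Et3N quench
Reagents that add atoms: none
Why: In this acid-catalysed acetal exchange PPTS generates the ethoxy-stabilised oxocarbenium ion from the excess acrolein acetal, each allylic alcohol traps it, and removal of ethanol drives both exchanges to the mixed acetals, which form as a mixture of epimers at the new acetal carbons.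

Step 15
Reactants: 23 (5E,8R,10S)-1,15-bis[(1-ethoxyprop-2-en-1-yl)oxy]-6,10-dimethyl-2,14-dimethylidenepentadec-5-en-8-yl acetate
Product: 25 (3E,6R,8S)-1,11-di(furan-3-yl)-4,8-dimethylundec-3-en-6-yl acetate, via bis(dihydrofuran) acetal 24 (not isolated)
Conditions: second-generation Grubbs catalyst (H2IMes)(PCy3)Cl2Ru=CHPh (2 × 5 mol%), CH2Cl2 (0.005 M), 40 °C; then PPTS (20 mol%), rt
Reagents that add atoms: none
Why: The ruthenium benzylidene initiates at each monosubstituted vinyl group of the acrolein acetals, and the resulting alkylidene reacts with the neighbouring 1,1-disubstituted alkene by [2+2] cycloaddition and cycloreversion through a ruthenacyclobutane, releasing ethene. The closest known reaction type is the ring-closing metathesis of allyl acrolein mixed acetals to 2-alkoxy-2,5-dihydrofurans followed by acid-induced loss of alcohol, here run at both chain ends of one molecule. Each ring closes as a five-membered ring by ring-closing metathesis (ring A at the end next to C1, ring B at the end next to C11), the new C=C bond joining ring carbons 3 and 4. No stereocentre is created: the acetal carbons are already present as epimer mixtures and become sp2 when PPTS eliminates ethanol from 24, and C6 and C8 are not touched. The step needs ring closure to win over cross-metathesis and oligomerisation, which high dilution and the five-membered ring size should secure. The chain E-C3=C4 alkene should stay out because it is trisubstituted and could only close an eight-membered or larger ring, and the 3-substitution pattern is fixed by the 2-alkylallyl ether.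

Compound list
1 | 2-bromoprop-2-en-1-ol | C=C(Br)CO | starting material
2 | [(2-bromoprop-2-en-1-yl)oxy](tert-butyl)dimethylsilane | C=C(Br)CO[Si](C)(C)C(C)(C)C | intermediate
3 | (2-tert-butoxy-2-oxoethyl)zinc bromide | CC(C)(C)OC(=O)C[Zn]Br | starting material
4 | tert-butyl 3-({[tert-butyl(dimethyl)silyl]oxy}methyl)but-3-enoate | C=C(CO[Si](C)(C)C(C)(C)C)CC(=O)OC(C)(C)C | intermediate
5 | 3-({[tert-butyl(dimethyl)silyl]oxy}methyl)but-3-en-1-ol | C=C(CO[Si](C)(C)C(C)(C)C)CCO | intermediate
6 | tert-butyl[(4-iodo-2-methylidenebutyl)oxy]dimethylsilane | C=C(CO[Si](C)(C)C(C)(C)C)CCI | intermediate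
7 | (S)-citronellol, (3S)-3,7-dimethyloct-6-en-1-ol | OCC[C@@H](C)CCC=C(C)C | starting material
8 | (S)-citronellal, (3S)-3,7-dimethyloct-6-enal | O=CC[C@@H](C)CCC=C(C)C | intermediate
9 | (4R,6S)-6,10-dimethylundec-9-en-1-yn-4-yl diisopinocampheylborinate | C#CC[C@H](OB([C@@H]1C[C@@H]2C[C@H]([C@H]1C)C2(C)C)[C@@H]1C[C@@H]2C[C@H]([C@H]1C)C2(C)C)C[C@@H](C)CCC=C(C)C | intermediate (not isolated)
10 | (4R,6S)-6,10-dimethylundec-9-en-1-yn-4-ol | O[C@@H](CC#C)C[C@@H](C)CCC=C(C)C | intermediate
11 | (4S,6R)-6-hydroxy-4-methylnon-8-ynal | O[C@@H](CC#C)C[C@@H](C)CCC=O | intermediate (not isolated)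
12 | (4S,6R)-4-methylnon-8-yne-1,6-diol | O[C@@H](CC#C)C[C@@H](C)CCCO | intermediate
13 | [(1E,4R,6S)-4,9-bis[(dimethylalumanyl)oxy]-2,6-dimethylnon-1-en-1-yl](dimethyl)alumane | C[Al](C)O[C@@H](C/C(C)=C/[Al](C)C)C[C@@H](C)CCCO[Al](C)C | intermediate (not isolated)
14 | (4S,6R,8E)-9-iodo-4,8-dimethylnon-8-ene-1,6-diol | O[C@@H](C/C(C)=C/I)C[C@@H](C)CCCO | intermediate
15 | (1E,4R,6S)-1,9-diiodo-2,6-dimethylnon-1-en-4-ol | O[C@@H](C/C(C)=C/I)C[C@@H](C)CCCI | intermediate
16 | (1E,4R,6S)-1,9-diiodo-2,6-dimethylnon-1-en-4-yl acetate | CC(=O)O[C@@H](C/C(C)=C/I)C[C@@H](C)CCCI | intermediate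
17 | [3-({[tert-butyl(dimethyl)silyl]oxy}methyl)but-3-en-1-yl]zinc iodide | C=C(CO[Si](C)(C)C(C)(C)C)CC[Zn]I | intermediate (not isolated)
18 | (5E,8R,10S)-1-{[tert-butyl(dimethyl)silyl]oxy}-13-iodo-6,10-dimethyl-2-methylidenetridec-5-en-8-yl acetate | CC(=O)O[C@@H](C/C(C)=C/CCC(=C)CO[Si](C)(C)C(C)(C)C)C[C@@H](C)CCCI | intermediate
19 | [(4S,6R,8E)-6-(acetyloxy)-13-{[tert-butyl(dimethyl)silyl]oxy}-4,8-dimethyl-12-methylidenetridec-8-en-1-yl]zinc iodide | CC(=O)O[C@@H](C/C(C)=C/CCC(=C)CO[Si](C)(C)C(C)(C)C)C[C@@H](C)CCC[Zn]I | intermediate (not isolated)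
20 | (5E,8R,10S)-1,15-bis{[tert-butyl(dimethyl)silyl]oxy}-6,10-dimethyl-2,14-dimethylidenepentadec-5-en-8-yl acetate | CC(=O)O[C@@H](C/C(C)=C/CCC(=C)CO[Si](C)(C)C(C)(C)C)C[C@@H](C)CCCC(=C)CO[Si](C)(C)C(C)(C)C | intermediate
21 | (5E,8R,10S)-1,15-dihydroxy-6,10-dimethyl-2,14-dimethylidenepentadec-5-en-8-yl acetate | CC(=O)O[C@@H](C/C(C)=C/CCC(=C)CO)C[C@@H](C)CCCC(=C)CO | intermediate
22 | acrolein diethyl acetal, 3,3-diethoxyprop-1-ene | C=CC(OCC)OCC | starting material
23 | (5E,8R,10S)-1,15-bis[(1-ethoxyprop-2-en-1-yl)oxy]-6,10-dimethyl-2,14-dimethylidenepentadec-5-en-8-yl acetate (mixture of acetal epimers) | CC(=O)O[C@@H](C/C(C)=C/CCC(=C)COC(OCC)C=C)C[C@@H](C)CCCC(=C)COC(OCC)C=C | intermediate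
24 | (3E,6R,8S)-1,11-bis(5-ethoxy-2,5-dihydrofuran-3-yl)-4,8-dimethylundec-3-en-6-yl acetate (mixture of acetal epimers) | CC(=O)O[C@@H](C/C(C)=C/CCC1=CC(OCC)OC1)C[C@@H](C)CCCC1=CC(OCC)OC1 | intermediate (not isolated)
25 | (3E,6R,8S)-1,11-di(furan-3-yl)-4,8-dimethylundec-3-en-6-yl acetate (CNP0309834.1) | CC(=O)O[C@@H](C/C(C)=C/CCc1ccoc1)C[C@@H](C)CCCc1ccoc1 | target

Total step count: 15. Longest linear sequence: 11 steps (steps 5 to 15, from (S)-citronellol).

Steps most likely to fail

Step 15. After the first ring has closed, the second closure may stall as the catalyst decays, the alkylidene may engage a second molecule (cross-metathesis, oligomerisation), or the dihydrofuran acetals may decompose before they aromatise. The fallback brings the furans in preformed by known sp3–sp2 Negishi couplings; it sets out from diiodide acetate 16 and comes back at 25. Commercial 2-(furan-3-yl)ethanol is converted with I2, PPh3 and imidazole into 3-(2-iodoethyl)furan F1. Zinc insertion gives [2-(furan-3-yl)ethyl]zinc iodide F2, which is coupled at the alkenyl iodide of 16 (Pd(PPh3)4, THF) to give (3E,6R,8S)-1-(furan-3-yl)-11-iodo-4,8-dimethylundec-3-en-6-yl acetate F3. Zinc insertion into its primary iodide gives the alkylzinc iodide F4, and coupling with commercial 3-bromofuran (Pd(OAc)2, SPhos) should give 25.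

Step 6. Facial selectivity in the allenylboration of an unbranched aldehyde may be insufficient, or the sense of attack may be opposite to the assumed one, so that C6 epimers form that are hard to separate. The fallback replaces reagent control by a catalyst-controlled resolution and a stereospecific epoxide opening; it sets out from 8 and comes back at 10. Corey–Chaykovsky methylenation (Me3SI, NaH, DMSO/THF) gives 2-[(2S)-2,6-dimethylhept-5-en-1-yl]oxirane F5 as both oxirane epimers. Hydrolytic kinetic resolution with (R,R)-(salen)Co(OAc), the acetate of the trivalent cobalt complex of N,N'-bis(3,5-di-tert-butylsalicylidene)cyclohexane-1,2-diamine, and 0.55 equiv of water should leave (2R)-2-[(2S)-2,6-dimethylhept-5-en-1-yl]oxirane F6 and convert the other epimer into (2S,4S)-4,8-dimethylnon-7-ene-1,2-diol F7, which is discarded. Lithium acetylide–ethylenediamine complex in DMSO opens F6 at its CH2 group, without touching the stereocentre, to give 10.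

Step 2. Transmetalation of the zinc enolate to the hindered alkenylpalladium bromide may be sluggish, or the 1,1-disubstituted alkene may migrate into conjugation with the ester, so that iodide 6 cannot be supplied. The fallback builds C1–C2 by alanate opening of ethylene oxide and installs both chain ends in one twofold Negishi coupling with 2. It sets out from diol 12 and comes back at 20, and steps 2 to 4 and 9 to 11 are then not needed. Carboalumination as in step 8 gives alkenylalane 13, which after addition of n-BuLi opens ethylene oxide to give (3E,6R,8S)-4,8-dimethylundec-3-ene-1,6,11-triol F8. Garegg–Samuelsson iodination of both primary hydroxyls gives (3E,6R,8S)-1,11-diiodo-4,8-dimethylundec-3-en-6-ol F9, and acetylation gives (3E,6R,8S)-1,11-diiodo-4,8-dimethylundec-3-en-6-yl acetate F10. Twofold zinc insertion gives the bis(zinc iodide) F11, and twofold coupling with 2 (Pd(OAc)2, SPhos) should give 20.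

Further compounds
F1 | step 15 | 3-(2-iodoethyl)furan | ICCc1ccoc1
F2 | step 15 | [2-(furan-3-yl)ethyl]zinc iodide | I[Zn]CCc1ccoc1
F3 | step 15 | (3E,6R,8S)-1-(furan-3-yl)-11-iodo-4,8-dimethylundec-3-en-6-yl acetate | CC(=O)O[C@@H](C/C(C)=C/CCc1ccoc1)C[C@@H](C)CCCI
F4 | step 15 | [(4S,6R,8E)-6-(acetyloxy)-11-(furan-3-yl)-4,8-dimethylundec-8-en-1-yl]zinc iodide | CC(=O)O[C@@H](C/C(C)=C/CCc1ccoc1)C[C@@H](C)CCC[Zn]I
F5 | step 6 | 2-[(2S)-2,6-dimethylhept-5-en-1-yl]oxirane (both epimers at the oxirane carbon) | C1OC1C[C@@H](C)CCC=C(C)C
F6 | step 6 | (2R)-2-[(2S)-2,6-dimethylhept-5-en-1-yl]oxirane | C1O[C@@H]1C[C@@H](C)CCC=C(C)C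
F7 | step 6 | (2S,4S)-4,8-dimethylnon-7-ene-1,2-diol | O[C@H](CO)C[C@@H](C)CCC=C(C)C
F8 | step 2 | (3E,6R,8S)-4,8-dimethylundec-3-ene-1,6,11-triol | O[C@@H](C/C(C)=C/CCO)C[C@@H](C)CCCO
F9 | step 2 | (3E,6R,8S)-1,11-diiodo-4,8-dimethylundec-3-en-6-ol | O[C@@H](C/C(C)=C/CCI)C[C@@H](C)CCCI
F10 | step 2 | (3E,6R,8S)-1,11-diiodo-4,8-dimethylundec-3-en-6-yl acetate | CC(=O)O[C@@H](C/C(C)=C/CCI)C[C@@H](C)CCCI
F11 | step 2 | [(3E,6R,8S)-6-(acetyloxy)-4,8-dimethylundec-3-ene-1,11-diyl]bis(zinc iodide) | CC(=O)O[C@@H](C/C(C)=C/CC[Zn]I)C[C@@H](C)CCC[Zn]I
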